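Target: 6-hydroxy-7-methoxy-3-(2,4,5-trimethoxyphenyl)chromen-4-one, an achiral isoflavone. The retrosynthesis first places a benzyl group on the C6 oxygen, then cuts O1–C2 (ring C), then C4a–C8a and C5–C6 together (ring A).
Enabling feature: ring A bears oxygen on C8a, C7 and C6, the C4 carbonyl carbon on C4a, and hydrogen on C5 and C8. C8a–C8–C7–C6 is therefore a 1,1,3,4-tetraoxygenated butadiene, and C4a–C5 is the triple bond of a terminal ynone.
Forward: ring B is bought as an acetophenone, and its side chain is reshaped into C3, C2 (a methoxymethylene carbon), C4 and the ethynyl unit C4a–C5. The diene comes in three steps from methyl 4-chloroacetoacetate and benzyl alcohol.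
Ring order: B (purchased), A (Diels–Alder reaction and aromatisation), C (acid-catalysed addition–elimination at C2). Hydrogenolysis then frees the C6 hydroxyl.
Stereochemistry: the target has no stereocentre. The alkene geometries of the precursors and the two sp3 ring carbons of the cycloadduct are all erased on the way.

Key step: step 9

Assumption: the diene is used as the mixture of double-bond isomers that silylation delivers, so it is drawn without alkene descriptors. The isomer whose benzyloxy group points away from the s-cis diene cavity is taken to be the reacting one.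

Step 1
Reactants: 1 methyl 4-chloro-3-oxobutanoate; 2 benzyl alcohol
Product: 3 methyl 4-(benzyloxy)-3-oxobutanoate
Conditions: NaH (2.2 equiv), THF, 0 °C → rt; 1 M HCl quench
Reagents that add atoms: none
Why: Williamson ether synthesis in which the first equivalent of NaH stores the β-keto ester as its unreactive sodium enolate, so sodium benzyl oxide only displaces the primary chloride by SN2 and neither ester exchange nor ketone attack competes.

Step 2
Reactants: 3 methyl 4-(benzyloxy)-3-oxobutanoate
Product: 4 methyl (E)-4-(benzyloxy)-3-methoxybut-2-enoate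
Conditions: HC(OMe)3, cat. H2SO4, MeOH, 50 °C
Reagents that add atoms: trimethyl orthoformate, COC(OC)OC
Why: Acid-catalysed enol etherification of a β-keto ester with an orthoformate, the usual entry to 3-methoxycrotonates, should give the ester-conjugated E enol ether under thermodynamic control and leaves the benzyl ether untouched.

Step 3
Reactants: 4 methyl (E)-4-(benzyloxy)-3-methoxybut-2-enoate
Product: 6 1-(benzyloxy)-2,4-dimethoxy-4-(trimethylsilyloxy)buta-1,3-diene, via lithium dienolate 5 (not isolated)
Conditions: LiN(iPr)2, THF, −78 °C; Me3SiCl, −78 °C → rt; pentane, filtration under argon, used crude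
Reagents that add atoms: chlorotrimethylsilane, C[Si](C)(C)Cl
Why: Kinetic γ-deprotonation of a 3-methoxycrotonate followed by O-silylation of the extended enolate is the standard preparation of Brassard-type mixed vinylketene acetals, and the CH2 next to the benzyloxy group is the only site that gives a conjugated anion.

Step 4
Reactants: 7 1-(2,4,5-trimethoxyphenyl)ethan-1-one
Product: 8 methyl 2-(2,4,5-trimethoxyphenyl)acetate
Conditions: Tl(NO3)3·3H2O, MeOH–HC(OMe)3, rt
Reagents that add atoms: methanol, CO
Why: McKillop–Taylor oxidative rearrangement, in which trivalent thallium adds to the enolised ketone and its departure as monovalent thallium drives a 1,2-shift of the very electron-rich aryl group, converting the aryl methyl ketone directly into the methyl arylacetate.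

Step 5
Reactants: 8 methyl 2-(2,4,5-trimethoxyphenyl)acetate
Product: 10 methyl (E)-3-methoxy-2-(2,4,5-trimethoxyphenyl)prop-2-enoate, via sodium formyl enolate 9 (not isolated)
Conditions: NaH, HCO2Me, DMF, 0 °C → rt; then Me2SO4, rt
Reagents that add atoms: methyl formate, COC=O; dimethyl sulfate, COS(=O)(=O)OC
Why: Crossed Claisen formylation followed by O-alkylation of the hard enolate oxygen with a hard methylating agent in a dipolar solvent is the established route to aryl β-methoxyacrylates and favours the E isomer, with methoxy and ester on opposite sides.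

Step 6
Reactants: 10 methyl (E)-3-methoxy-2-(2,4,5-trimethoxyphenyl)prop-2-enoate
Product: 11 (E)-3-methoxy-2-(2,4,5-trimethoxyphenyl)prop-2-enoic acid
Conditions: LiOH·H2O, THF–MeOH–H2O, 50 °C; then 1 M HCl to pH 3, 0 °C
Reagents that add atoms: lithium hydroxide monohydrate, [Li+].[OH-].O
Why: Saponification by acyl–oxygen cleavage is known to leave the push–pull double bond of β-methoxyacrylates intact, and cold acidification to pH 3 avoids protonation of the enol ether.

Step 7
Reactants: 11 (E)-3-methoxy-2-(2,4,5-trimethoxyphenyl)prop-2-enoic acid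
Product: 13 (E)-N,3-dimethoxy-N-methyl-2-(2,4,5-trimethoxyphenyl)prop-2-enamide, via acyl imidazolide 12 (not isolated)
Conditions: 1,1'-carbonyldiimidazole (CDI), CH2Cl2, rt; then MeNH(OMe)·HCl, rt
Reagents that add atoms: N,O-dimethylhydroxylamine hydrochloride, CNOC.Cl
Why: Amide coupling through the acyl imidazolide runs close to neutrality and without strong acid or base, so the enol ether is spared while the Weinreb amide forms.

Step 8
Reactants: 13 (E)-N,3-dimethoxy-N-methyl-2-(2,4,5-trimethoxyphenyl)prop-2-enamide; 14 ethynylmagnesium bromide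
Product: 16 (E)-1-methoxy-2-(2,4,5-trimethoxyphenyl)pent-1-en-4-yn-3-one, via magnesium chelate 15 (not isolated)
Conditions: HC≡CMgBr (2.5 equiv), THF, 0 °C → rt; inverse quench into aq NaHSO4/Et2O, 0 °C; used promptly
Reagents that add atoms: none
Why: Weinreb ketone synthesis, in which the five-membered magnesium chelate holds the tetrahedral adduct until the quench so only one alkynyl group enters, the alkynyl Grignard reagent prefers 1,2- over conjugate attack, and pouring into cold acid protonates the released amine before it can add to the ynone.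

Step 9
Reactants: 6 1-(benzyloxy)-2,4-dimethoxy-4-(trimethylsilyloxy)buta-1,3-diene; 16 (E)-1-methoxy-2-(2,4,5-trimethoxyphenyl)pent-1-en-4-yn-3-one
Product: 18 (E)-1-[5-(benzyloxy)-2-hydroxy-4-methoxyphenyl]-3-methoxy-2-(2,4,5-trimethoxyphenyl)prop-2-en-1-one, via cyclohexadiene cycloadduct 17 (not isolated)
Conditions: 6 (1.5 equiv), toluene, rt → 70 °C; then THF–0.1 M aq HCl, 0 °C
Reagents that add atoms: none
Why: The electron-rich vinylketene acetal and the electron-poor alkyne combine in a normal-electron-demand, concerted but strongly asynchronous [4+2] cycloaddition in which the C6 terminus of the diene bonds ahead to the unsubstituted alkyne carbon C5 and the ketene acetal carbon C8a follows onto the acyl-bearing carbon C4a, which is the Brassard-type Diels–Alder benzannulation known for mixed vinylketene acetals with acetylenic ketones and esters. Ring A closes as a six-membered carbocycle by this intermolecular [4+2] mode, two C–C bonds being made at once, and first appears as cyclohexa-1,4-diene 17. Dilute acid ionises the acetal carbon C8a, C6 gives up its hydrogen and the silyl ether is hydrolysed, so 17 aromatises with loss of methanol and trimethylsilanol, and the benzyloxy group has to stay because aromatisation requires a leaving group from C8a and a proton from C6. The C6 and C8a stereocentres of 17 are uncontrolled and disappear on aromatisation, so no stereocontrol element is needed. Regioselectivity rests on matched polarisation, since the two oxygens on C8a and the C7 methoxy group push electron density onto C6 and outweigh the single opposing benzyloxy donor, while the ketone makes C5 the electrophilic alkyne carbon. Chemoselectivity rests on the low-lying LUMO and open access of the terminal ynone compared with the trisubstituted push–pull β-methoxyenone alkene, which is a poor dienophile.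

Step 10
Reactants: 18 (E)-1-[5-(benzyloxy)-2-hydroxy-4-methoxyphenyl]-3-methoxy-2-(2,4,5-trimethoxyphenyl)prop-2-en-1-one
Product: 19 6-(benzyloxy)-7-methoxy-3-(2,4,5-trimethoxyphenyl)-4H-chromen-4-one
Conditions: cat. TsOH·H2O, toluene, 80 °C
Reagents that add atoms: none
Why: Acid-catalysed intramolecular oxa-Michael addition of the C8a hydroxyl to C2 (6-endo-trig) followed by β-elimination of methanol, the addition–elimination on a vinylogous ester that ends classical isoflavone syntheses, closes ring C and is driven by formation of the aromatic 4-pyranone.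

Step 11
Reactants: 19 6-(benzyloxy)-7-methoxy-3-(2,4,5-trimethoxyphenyl)-4H-chromen-4-one
Product: 20 6-hydroxy-7-methoxy-3-(2,4,5-trimethoxyphenyl)-4H-chromen-4-one
Conditions: H2 (1 atm), 10% Pd/C, EtOAc–MeOH, rt, stopped after one equivalent of H2
Reagents that add atoms: none
Why: Catalytic hydrogenolysis of an aryl benzyl ether is faster than saturation of the conjugated C2–C3 bond and is routinely used on benzyloxyisoflavones, while the methyl ethers are inert.

Compound list
1 | methyl 4-chloro-3-oxobutanoate | COC(=O)CC(=O)CCl | starting material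
2 | benzyl alcohol | OCc1ccccc1 | starting material
3 | methyl 4-(benzyloxy)-3-oxobutanoate | COC(=O)CC(=O)COCc1ccccc1 | intermediate
4 | methyl (E)-4-(benzyloxy)-3-methoxybut-2-enoate | CO/C(COCc1ccccc1)=C/C(=O)OC | intermediate
5 | lithium 4-(benzyloxy)-1,3-dimethoxybuta-1,3-dien-1-olate (not isolated) | [Li+].COC([O-])=CC(OC)=COCc1ccccc1 | intermediate
6 | 1-(benzyloxy)-2,4-dimethoxy-4-(trimethylsilyloxy)buta-1,3-diene (mixture of double-bond isomers) | COC(O[Si](C)(C)C)=CC(OC)=COCc1ccccc1 | intermediate
7 | 1-(2,4,5-trimethoxyphenyl)ethan-1-one | CC(=O)c1cc(OC)c(OC)cc1OC | starting material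
8 | methyl 2-(2,4,5-trimethoxyphenyl)acetate | COC(=O)Cc1cc(OC)c(OC)cc1OC | intermediate
9 | sodium 3-methoxy-3-oxo-2-(2,4,5-trimethoxyphenyl)prop-1-en-1-olate (not isolated) | [Na+].[O-]C=C(C(=O)OC)c1cc(OC)c(OC)cc1OC | intermediate
10 | methyl (E)-3-methoxy-2-(2,4,5-trimethoxyphenyl)prop-2-enoate | CO/C=C(/C(=O)OC)c1cc(OC)c(OC)cc1OC | intermediate
11 | (E)-3-methoxy-2-(2,4,5-trimethoxyphenyl)prop-2-enoic acid | CO/C=C(/C(=O)O)c1cc(OC)c(OC)cc1OC | intermediate
12 | (E)-1-(1H-imidazol-1-yl)-3-methoxy-2-(2,4,5-trimethoxyphenyl)prop-2-en-1-one (not isolated) | CO/C=C(/C(=O)n1ccnc1)c1cc(OC)c(OC)cc1OC | intermediate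
13 | (E)-N,3-dimethoxy-N-methyl-2-(2,4,5-trimethoxyphenyl)prop-2-enamide | CO/C=C(/C(=O)N(C)OC)c1cc(OC)c(OC)cc1OC | intermediate
14 | ethynylmagnesium bromide | C#C[Mg]Br | starting material
15 | bromomagnesium alkoxide of (E)-1-methoxy-3-[methoxy(methyl)amino]-2-(2,4,5-trimethoxyphenyl)pent-1-en-4-yn-3-ol (racemic chelate, not isolated) | CO/C=C(/C(O[Mg]Br)(C#C)N(C)OC)c1cc(OC)c(OC)cc1OC | intermediate
16 | (E)-1-methoxy-2-(2,4,5-trimethoxyphenyl)pent-1-en-4-yn-3-one | CO/C=C(/C(=O)C#C)c1cc(OC)c(OC)cc1OC | intermediate
17 | (E)-1-[3-(benzyloxy)-4,6-dimethoxy-6-(trimethylsilyloxy)cyclohexa-1,4-dien-1-yl]-3-methoxy-2-(2,4,5-trimethoxyphenyl)prop-2-en-1-one (racemic mixture of diastereomers, not isolated) | CO/C=C(/C(=O)C1=CC(OCc2ccccc2)C(OC)=CC1(OC)O[Si](C)(C)C)c1cc(OC)c(OC)cc1OC | intermediate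
18 | (E)-1-[5-(benzyloxy)-2-hydroxy-4-methoxyphenyl]-3-methoxy-2-(2,4,5-trimethoxyphenyl)prop-2-en-1-one | CO/C=C(/C(=O)c1cc(OCc2ccccc2)c(OC)cc1O)c1cc(OC)c(OC)cc1OC | intermediate
19 | 6-(benzyloxy)-7-methoxy-3-(2,4,5-trimethoxyphenyl)-4H-chromen-4-one | COc1cc2occ(-c3cc(OC)c(OC)cc3OC)c(=O)c2cc1OCc1ccccc1 | intermediate
20 | 6-hydroxy-7-methoxy-3-(2,4,5-trimethoxyphenyl)-4H-chromen-4-one (CNP0328698.0) | COc1cc2occ(-c3cc(OC)c(OC)cc3OC)c(=O)c2cc1O | target

Total step count: 11.
Longest linear sequence: 8 steps (7 → 8 → 10 → 11 → 13 → 16 → 18 → 19 → 20). The diene arm (1 → 3 → 4 → 6) joins at step 9.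

Steps most likely to fail

1. Step 9 (cycloaddition and aromatisation).
- What may go wrong: the diene may add to the ynone only in the Mukaiyama–Michael sense without forming the second bond. The terminal ynone may polymerise on warming. The diene isomer with an inward benzyloxy group may fail to reach the s-cis geometry. Early loss of methanol towards 19 during work-up would be harmless.
- Fallback: ring A is taken from an existing arene instead of being built. Setting out from 8, saponification with NaOH in aqueous methanol gives 2-(2,4,5-trimethoxyphenyl)acetic acid F1. Friedel–Crafts acylation of commercial 2-methoxyhydroquinone with this acid in BF3·OEt2 at 80 °C goes para to the methoxy group and ortho to a hydroxyl, and gives 1-(2,5-dihydroxy-4-methoxyphenyl)-2-(2,4,5-trimethoxyphenyl)ethan-1-one F2. A Vilsmeier-type one-carbon insertion with DMF, BF3·OEt2 and MeSO2Cl at 60 °C then formylates the methylene group and closes ring C. The sequence comes back to the route at 20.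

2. Step 8 (ethynylation of the Weinreb amide).
- What may go wrong: attack at the β-methoxy carbon with loss of methoxide, addition of the liberated N,O-dimethylhydroxylamine to the fresh ynone during the quench, or polymerisation on concentration.
- Fallback: the ketone is reached through the alcohol oxidation level. Setting out from 13, reduction with iBu2AlH in THF at −78 °C gives (E)-3-methoxy-2-(2,4,5-trimethoxyphenyl)prop-2-enal F3. This aldehyde takes up 14 by clean 1,2-addition to give racemic (E)-1-methoxy-2-(2,4,5-trimethoxyphenyl)pent-1-en-4-yn-3-ol F4. Neutral oxidation of this doubly activated alcohol with MnO2 in CH2Cl2 comes back to the route at 16, with no amine present at the ynone stage.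

3. Step 3 (formation of the vinylketene acetal).
- What may go wrong: incomplete γ-deprotonation, silylation on carbon, hydrolysis during handling, or predominance of the unreactive alkene geometry.
- Fallback: the C7 oxygen is carried as a silyl ether and methylated after ring C is closed. Setting out from 3, soft enolisation with Et3N and Me3SiCl in toluene gives methyl (Z)-4-(benzyloxy)-3-(trimethylsilyloxy)but-2-enoate F5. Treatment with LiN(iPr)2 and Me3SiCl in THF at −78 °C gives the Chan-type diene 1-(benzyloxy)-4-methoxy-2,4-bis(trimethylsilyloxy)buta-1,3-diene F6, a class documented for 4-alkoxyacetoacetates and more nucleophilic than 6. Cycloaddition with 16 and dilute acid work-up gives (E)-1-[5-(benzyloxy)-2,4-dihydroxyphenyl]-3-methoxy-2-(2,4,5-trimethoxyphenyl)prop-2-en-1-one F7. Catalytic TsOH·H2O in toluene closes ring C to 6-(benzyloxy)-7-hydroxy-3-(2,4,5-trimethoxyphenyl)-4H-chromen-4-one F8. Methylation of its single free phenol with MeI and K2CO3 in acetone comes back to the route at 19.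

Further compounds
F1 | step 9 | 2-(2,4,5-trimethoxyphenyl)acetic acid | OC(=O)Cc1cc(OC)c(OC)cc1OC
F2 | step 9 | 1-(2,5-dihydroxy-4-methoxyphenyl)-2-(2,4,5-trimethoxyphenyl)ethan-1-one | COc1cc(O)c(cc1O)C(=O)Cc1cc(OC)c(OC)cc1OC
F3 | step 8 | (E)-3-methoxy-2-(2,4,5-trimethoxyphenyl)prop-2-enal | CO/C=C(/C=O)c1cc(OC)c(OC)cc1OC
F4 | step 8 | (E)-1-methoxy-2-(2,4,5-trimethoxyphenyl)pent-1-en-4-yn-3-ol (racemic) | CO/C=C(/C(O)C#C)c1cc(OC)c(OC)cc1OC
F5 | step 3 | methyl (Z)-4-(benzyloxy)-3-(trimethylsilyloxy)but-2-enoate | COC(=O)/C=C(/COCc1ccccc1)O[Si](C)(C)C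
F6 | step 3 | 1-(benzyloxy)-4-methoxy-2,4-bis(trimethylsilyloxy)buta-1,3-diene (mixture of double-bond isomers) | COC(O[Si](C)(C)C)=CC(O[Si](C)(C)C)=COCc1ccccc1
F7 | step 3 | (E)-1-[5-(benzyloxy)-2,4-dihydroxyphenyl]-3-methoxy-2-(2,4,5-trimethoxyphenyl)prop-2-en-1-one | CO/C=C(/C(=O)c1cc(OCc2ccccc2)c(O)cc1O)c1cc(OC)c(OC)cc1OC
F8 | step 3 | 6-(benzyloxy)-7-hydroxy-3-(2,4,5-trimethoxyphenyl)-4H-chromen-4-one | COc1cc(OC)c(cc1OC)-c1coc2cc(O)c(OCc3ccccc3)cc2c1=O
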